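**Retrosynthetic overview**
- The C40 skeleton is cut at C11=C12 and C11'=C12' into a diol-end C15 phosphonium salt, the C10 trienedial and a furanoid-end C15 phosphonium salt (two Wittig olefinations).
- Furanoid end: one PdCl2-catalysed domino on an acyclic α-hydroxyallene closes the dihydrofuran and the cyclohexane together; the allene axis becomes C-5' and the carbinol carbon is C-8'.
- The allenol comes from an enynol by Sharpless epoxidation, anti-SN2' methyl-copper opening (centre to axis), glycol cleavage and catalytic asymmetric alkenylzinc addition.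
- Diol end: 2,2,6-trimethylcyclohexanone, asymmetric enol-ether oxidation (C-5), Felkin–Anh acetylide addition (C-6, cis-diol), trans-hydroalumination.
- Ring order: the left cyclohexane is present from the start; the right dihydrofuran and right cyclohexane form in the same operation (step 7).

Assumption: the catalyst enantiomer named in step 6 shows the facial sense known for simpler substrates; if not, the mirror-image catalyst is taken.

**Route**

Step 1
Reactants: 1 (2E)-pent-2-en-4-yn-1-ol; 2 5-bromo-2-methylpent-1-ene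
Product: 4 (2E)-9-methyldeca-2,9-dien-4-yn-1-ol, via dilithium alkoxide acetylide 3 (not isolated)
Conditions: n-BuLi (2.1 equiv), THF/DMPU, −78 °C; 2, −78 → 25 °C; H2O
Reagents that add atoms: none
Why: Acetylide alkylation: the dianion of 1 reacts with the primary bromide only at the acetylide carbon, the lithium alkoxide being far less nucleophilic.

Step 2
Reactants: 4 (2E)-9-methyldeca-2,9-dien-4-yn-1-ol
Product: 5 [(2S,3S)-3-(6-methylhept-6-en-1-yn-1-yl)oxiran-2-yl]methanol
Conditions: Ti(OiPr)4 (10 mol%), L-(+)-diethyl tartrate (12 mol%), t-BuOOH, 4 Å sieves, CH2Cl2, −20 °C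
Reagents that add atoms: tert-butyl hydroperoxide, CC(C)(C)OO
Why: Sharpless asymmetric epoxidation of the (E)-allylic alcohol with the L-tartrate gives the (2S,3S)-epoxide (C-3 later fixes the allene axis), while the isolated alkene and the alkyne are not allylic alcohols and stay untouched.

Step 3
Reactants: 5 [(2S,3S)-3-(6-methylhept-6-en-1-yn-1-yl)oxiran-2-yl]methanol
Product: 6 (2R,Ra)-5,9-dimethyldeca-3,4,9-triene-1,2-diol
Conditions: MeMgBr (3 equiv), CuBr·SMe2 (10 mol%), P(OEt)3 (20 mol%), THF, −40 → 0 °C; H2O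
Reagents that add atoms: methylmagnesium bromide, C[Mg]Br
Why: Copper-catalysed anti-SN2' opening of the alkynyl oxirane (Krause-type) delivers methyl to the alkyne terminus opposite the leaving C–O bond, so the (3S) centre is transferred to the (Ra) allene axis and C-2 keeps its oxygen.

Step 4
Reactants: 6 (2R,Ra)-5,9-dimethyldeca-3,4,9-triene-1,2-diol
Product: 7 (Ra)-4,8-dimethylnona-2,3,8-trienal
Conditions: NaIO4, NaHCO3, CH2Cl2/H2O, 0 °C; used crude
Reagents that add atoms: none
Why: Periodate glycol cleavage removes C-1 as formaldehyde and turns the carbinol carbon into the aldehyde under neutral conditions that leave the allene axis intact.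

Step 5
Reactants: 8 but-2-yn-1-ol
Product: 9 tert-butyl(but-2-yn-1-yloxy)dimethylsilane
Conditions: t-BuMe2SiCl, imidazole, CH2Cl2, 25 °C
Reagents that add atoms: tert-butyl(chloro)dimethylsilane, CC(C)(C)[Si](C)(C)Cl
Why: Standard imidazole-promoted silylation of a primary alcohol.

Step 6
Reactants: 7 (Ra)-4,8-dimethylnona-2,3,8-trienal; 9 tert-butyl(but-2-yn-1-yloxy)dimethylsilane
Product: 12 (2E,4R,Ra)-1-[(tert-butyldimethylsilyl)oxy]-3,7,11-trimethyldodeca-2,5,6,11-tetraen-4-ol, via alkenylzirconocene chloride 10 (not isolated), via alkenyl(methyl)zinc 11 (not isolated)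
Conditions: 9, Cp2Zr(H)Cl (1.5 equiv), CH2Cl2, 25 °C; Me2Zn, toluene, −65 °C; (2S)-(−)-3-exo-morpholinoisoborneol (10 mol%), 7, −30 → 0 °C; H2O
Reagents that add atoms: none
Why: Syn-hydrozirconation puts the metal on the methyl-bearing alkyne carbon (E-alkenyl), Zr-to-Zn transmetalation and amino-alcohol-catalysed alkenylzinc addition to the aldehyde (Wipf–Oppolzer type) set the (4R) carbinol by catalyst control, independent of the remote axis.

Step 7
Reactants: 12 (2E,4R,Ra)-1-[(tert-butyldimethylsilyl)oxy]-3,7,11-trimethyldodeca-2,5,6,11-tetraen-4-ol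
Product: 13 tert-butyldimethyl({(2E)-3-[(2R,7aR)-4,4,7a-trimethyl-2,4,5,6,7,7a-hexahydro-1-benzofuran-2-yl]but-2-en-1-yl}oxy)silane
Conditions: PdCl2(MeCN)2 (10 mol%), DMA, 25 → 50 °C
Reagents that add atoms: none
Why: Proposed new method: PdCl2 activates the allene and the C-4 hydroxyl attacks the methyl-bearing allene terminus (5-endo oxypalladation, anti to the metal), so the (Ra) axis becomes the (7aR) quaternary centre while C-2 keeps its (R) configuration; the resulting 3-palladio-2,5-dihydrofuran inserts the pendant 1,1-disubstituted alkene in a 6-exo Heck-type step that closes the cyclohexane and leaves a neopentyl alkylpalladium chloride without β-hydrogen, and protonolysis of that C–Pd bond by the HCl released in the first step gives the geminal dimethyl group and returns divalent palladium; the closest known reactions are the PdCl2-catalysed cyclisation–coupling of 2,3-allenols with allyl halides (oxypalladation then alkene insertion with axis-to-centre chirality transfer) and halide-assisted protonolysis of C–Pd bonds in enyne cyclisations.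

Step 8
Reactants: 13 tert-butyldimethyl({(2E)-3-[(2R,7aR)-4,4,7a-trimethyl-2,4,5,6,7,7a-hexahydro-1-benzofuran-2-yl]but-2-en-1-yl}oxy)silane
Product: 15 triphenyl{(2E)-3-[(2R,7aR)-4,4,7a-trimethyl-2,4,5,6,7,7a-hexahydro-1-benzofuran-2-yl]but-2-en-1-yl}phosphonium bromide, via allylic bromide 14 (not isolated)
Conditions: PPh3Br2, 2,6-lutidine (cat.), CH2Cl2, 0 °C; then PPh3, 25 °C
Reagents that add atoms: dibromotriphenylphosphorane, BrP(Br)(c1ccccc1)(c1ccccc1)c1ccccc1; triphenylphosphane, c1ccccc1P(c1ccccc1)c1ccccc1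
Why: PPh3Br2 exchanges the allylic silyl ether directly for bromide under neutral conditions and SN2 quaternisation of PPh3 gives the Wittig salt without isolating the labile bromide and without acid that could epimerise C-2.

Step 9
Reactants: 16 2,2,6-trimethylcyclohexan-1-one
Product: 17 trimethyl[(2,6,6-trimethylcyclohex-1-en-1-yl)oxy]silane
Conditions: LiN(iPr)2, THF, −78 → 0 °C; Me3SiCl
Reagents that add atoms: chlorotrimethylsilane, C[Si](C)(C)Cl
Why: C-6 is the only enolisable position, so deprotonation and O-silylation give a single tetrasubstituted silyl enol ether.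

Step 10
Reactants: 17 trimethyl[(2,6,6-trimethylcyclohex-1-en-1-yl)oxy]silane
Product: 18 (2R)-2-hydroxy-2,6,6-trimethylcyclohexan-1-one
Conditions: Shi diacetonide ketone (30 mol%, of the handedness that delivers the (2R) product), KHSO5, K2CO3, MeCN/CH2(OMe)2/H2O, 0 °C; then citric acid (cat.), MeOH
Reagents that add atoms: potassium peroxymonosulfate KHSO5, [K+].[O-]S(=O)(=O)OO
Why: Shi-type asymmetric dioxirane epoxidation of the silyl enol ether and collapse of the silyloxy epoxide (catalytic Rubottom-type oxidation) create the tertiary carbinol, the spiro transition state of the chiral dioxirane selecting the face that gives (R).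

Step 11
Reactants: 18 (2R)-2-hydroxy-2,6,6-trimethylcyclohexan-1-one; 19 (2E)-3-methylpent-2-en-4-yn-1-ol
Product: 22 (1R,2R)-1-[(3E)-5-hydroxy-3-methylpent-3-en-1-yn-1-yl]-2,6,6-trimethylcyclohexane-1,2-diol, via trimethylsilyl ether 20 (not isolated), via dilithium alkoxide acetylide 21 (not isolated)
Conditions: 18, LiN(SiMe3)2, Me3SiCl, THF, −78 → 0 °C; 19, n-BuLi (2.1 equiv), THF, −78 °C, then 20, −78 → −20 °C; K2CO3 (cat.), MeOH, 25 °C
Reagents that add atoms: none
Why: Acetylide 1,2-addition to the α-silyloxy ketone follows the polar Felkin–Anh model (non-chelating axial OSiMe3 antiperiplanar to the incoming nucleophile), so the new hydroxyl ends cis to the C-2 oxygen and the (1R,2R) cis-diol results after methanolysis of the silyl group.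

Step 12
Reactants: 22 (1R,2R)-1-[(3E)-5-hydroxy-3-methylpent-3-en-1-yn-1-yl]-2,6,6-trimethylcyclohexane-1,2-diol
Product: 23 (1S,2R)-1-[(1E,3E)-5-hydroxy-3-methylpenta-1,3-dien-1-yl]-2,6,6-trimethylcyclohexane-1,2-diol
Conditions: NaAlH2(OCH2CH2OMe)2 (4 equiv), THF, 0 → 25 °C; aq NaOH
Reagents that add atoms: none
Why: Alkoxide-directed trans-hydroalumination of the propargylic alcohol gives only the (E)-alkene after protonolysis and touches no stereocentre.

Step 13
Reactants: 23 (1S,2R)-1-[(1E,3E)-5-hydroxy-3-methylpenta-1,3-dien-1-yl]-2,6,6-trimethylcyclohexane-1,2-diol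
Product: 25 {(2E,4E)-5-[(1S,2R)-1,2-dihydroxy-2,6,6-trimethylcyclohexyl]-3-methylpenta-2,4-dien-1-yl}triphenylphosphonium bromide, via dienyl bromide 24 (not isolated)
Conditions: CBr4, PPh3 (2.5 equiv), 2,6-lutidine, CH2Cl2, −30 → 25 °C
Reagents that add atoms: tetrabromomethane, BrC(Br)(Br)Br; triphenylphosphane, c1ccccc1P(c1ccccc1)c1ccccc1
Why: Appel bromination is selective for the primary allylic alcohol over the two tertiary ones and the excess phosphane quaternises the bromide in situ (SN2), so the acid-labile tertiary allylic diol never meets acid.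

Step 14
Reactants: 15 triphenyl{(2E)-3-[(2R,7aR)-4,4,7a-trimethyl-2,4,5,6,7,7a-hexahydro-1-benzofuran-2-yl]but-2-en-1-yl}phosphonium bromide; 26 (2E,4E,6E)-2,7-dimethylocta-2,4,6-trienedial (3 equiv)
Product: 28 (2E,4E,6E,8E,10E)-2,7,11-trimethyl-11-[(2R,7aR)-4,4,7a-trimethyl-2,4,5,6,7,7a-hexahydro-1-benzofuran-2-yl]undeca-2,4,6,8,10-pentaenal, via phosphorus ylide 27 (not isolated)
Conditions: NaOMe, CH2Cl2/MeOH, −10 → 25 °C; then heptane, 85 °C
Reagents that add atoms: none
Why: Wittig olefination of the allylic ylide with an excess of the symmetric dialdehyde gives the mono-adduct, and thermal equilibration turns the new disubstituted double bond to E.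

Step 15
Reactants: 25 {(2E,4E)-5-[(1S,2R)-1,2-dihydroxy-2,6,6-trimethylcyclohexyl]-3-methylpenta-2,4-dien-1-yl}triphenylphosphonium bromide; 28 (2E,4E,6E,8E,10E)-2,7,11-trimethyl-11-[(2R,7aR)-4,4,7a-trimethyl-2,4,5,6,7,7a-hexahydro-1-benzofuran-2-yl]undeca-2,4,6,8,10-pentaenal
Product: 30 (5R,6S,5'R,8'R)-5',8'-epoxy-5,6,5',8'-tetrahydro-β,β-carotene-5,6-diol, via phosphorus ylide 29 (not isolated)
Conditions: NaOMe, CH2Cl2/MeOH, 0 → 25 °C; then EtOAc/heptane, 70 °C, dark
Reagents that add atoms: none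
Why: The second Wittig olefination joins the halves at C11=C12, tolerates the free tertiary hydroxyls, and thermal equilibration gives the all-E polyene without touching the four stereocentres.

**Compound list**
(Allene axes are written with the stereo tag on the central carbon and an explicit hydrogen on the CH terminus.)

1 | (2E)-pent-2-en-4-yn-1-ol | C#C/C=C/CO | starting material
2 | 5-bromo-2-methylpent-1-ene | C=C(C)CCCBr | starting material
3 | dilithium (3E)-5-oxidopent-3-en-1-yn-1-ide | [Li+].[Li+].[C-]#C/C=C/C[O-] | intermediate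
4 | (2E)-9-methyldeca-2,9-dien-4-yn-1-ol | C=C(C)CCCC#C/C=C/CO | intermediate
5 | [(2S,3S)-3-(6-methylhept-6-en-1-yn-1-yl)oxiran-2-yl]methanol | OC[C@@H]1O[C@H]1C#CCCCC(C)=C | intermediate
6 | (2R,Ra)-5,9-dimethyldeca-3,4,9-triene-1,2-diol | OC[C@H](O)C([H])=[C@]=C(C)CCCC(C)=C | intermediate
7 | (Ra)-4,8-dimethylnona-2,3,8-trienal | O=CC([H])=[C@]=C(C)CCCC(C)=C | intermediate
8 | but-2-yn-1-ol | CC#CCO | starting material
9 | tert-butyl(but-2-yn-1-yloxy)dimethylsilane | CC#CCO[Si](C)(C)C(C)(C)C | intermediate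
10 | chlorido{(2E)-4-[(tert-butyldimethylsilyl)oxy]but-2-en-2-yl}bis(cyclopentadienyl)zirconium | CC(C)(C)[Si](C)(C)OC/C=C(\C)[Zr](Cl)(C1C=CC=C1)C1C=CC=C1 | intermediate
11 | {(2E)-4-[(tert-butyldimethylsilyl)oxy]but-2-en-2-yl}(methyl)zinc | CC(C)(C)[Si](C)(C)OC/C=C(\C)[Zn]C | intermediate
12 | (2E,4R,Ra)-1-[(tert-butyldimethylsilyl)oxy]-3,7,11-trimethyldodeca-2,5,6,11-tetraen-4-ol | CC(C)(C)[Si](C)(C)OC/C=C(\C)[C@H](O)C([H])=[C@]=C(C)CCCC(C)=C | intermediate
13 | tert-butyldimethyl({(2E)-3-[(2R,7aR)-4,4,7a-trimethyl-2,4,5,6,7,7a-hexahydro-1-benzofuran-2-yl]but-2-en-1-yl}oxy)silane | CC(C)(C)[Si](C)(C)OC/C=C(\C)[C@H]1C=C2C(C)(C)CCC[C@@]2(C)O1 | intermediate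
14 | (2R,7aR)-2-[(2E)-4-bromobut-2-en-2-yl]-4,4,7a-trimethyl-2,4,5,6,7,7a-hexahydro-1-benzofuran | BrC/C=C(\C)[C@H]1C=C2C(C)(C)CCC[C@@]2(C)O1 | intermediate
15 | triphenyl{(2E)-3-[(2R,7aR)-4,4,7a-trimethyl-2,4,5,6,7,7a-hexahydro-1-benzofuran-2-yl]but-2-en-1-yl}phosphonium bromide | [Br-].c1ccccc1[P+](c1ccccc1)(c1ccccc1)C/C=C(\C)[C@H]1C=C2C(C)(C)CCC[C@@]2(C)O1 | intermediate
16 | 2,2,6-trimethylcyclohexan-1-one | CC1CCCC(C)(C)C1=O | starting material
17 | trimethyl[(2,6,6-trimethylcyclohex-1-en-1-yl)oxy]silane | CC1=C(O[Si](C)(C)C)C(C)(C)CCC1 | intermediate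
18 | (2R)-2-hydroxy-2,6,6-trimethylcyclohexan-1-one | O=C1C(C)(C)CCC[C@@]1(C)O | intermediate
19 | (2E)-3-methylpent-2-en-4-yn-1-ol | C#C/C(C)=C/CO | starting material
20 | (2R)-2,6,6-trimethyl-2-[(trimethylsilyl)oxy]cyclohexan-1-one | O=C1C(C)(C)CCC[C@@]1(C)O[Si](C)(C)C | intermediate
21 | dilithium (3E)-3-methyl-5-oxidopent-3-en-1-yn-1-ide | [Li+].[Li+].[C-]#C/C(C)=C/C[O-] | intermediate
22 | (1R,2R)-1-[(3E)-5-hydroxy-3-methylpent-3-en-1-yn-1-yl]-2,6,6-trimethylcyclohexane-1,2-diol | OC/C=C(\C)C#C[C@]1(O)C(C)(C)CCC[C@@]1(C)O | intermediate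
23 | (1S,2R)-1-[(1E,3E)-5-hydroxy-3-methylpenta-1,3-dien-1-yl]-2,6,6-trimethylcyclohexane-1,2-diol | OC/C=C(C)/C=C/[C@]1(O)C(C)(C)CCC[C@@]1(C)O | intermediate
24 | (1S,2R)-1-[(1E,3E)-5-bromo-3-methylpenta-1,3-dien-1-yl]-2,6,6-trimethylcyclohexane-1,2-diol | BrC/C=C(C)/C=C/[C@]1(O)C(C)(C)CCC[C@@]1(C)O | intermediate
25 | {(2E,4E)-5-[(1S,2R)-1,2-dihydroxy-2,6,6-trimethylcyclohexyl]-3-methylpenta-2,4-dien-1-yl}triphenylphosphonium bromide | [Br-].c1ccccc1[P+](c1ccccc1)(c1ccccc1)C/C=C(C)/C=C/[C@]1(O)C(C)(C)CCC[C@@]1(C)O | intermediate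
26 | (2E,4E,6E)-2,7-dimethylocta-2,4,6-trienedial | O=C/C(C)=C/C=C/C=C(C)/C=O | starting material
27 | triphenyl{(2E)-3-[(2R,7aR)-4,4,7a-trimethyl-2,4,5,6,7,7a-hexahydro-1-benzofuran-2-yl]but-2-en-1-ylidene}-λ5-phosphane | c1ccccc1P(c1ccccc1)(c1ccccc1)=C/C=C(\C)[C@H]1C=C2C(C)(C)CCC[C@@]2(C)O1 | intermediate
28 | (2E,4E,6E,8E,10E)-2,7,11-trimethyl-11-[(2R,7aR)-4,4,7a-trimethyl-2,4,5,6,7,7a-hexahydro-1-benzofuran-2-yl]undeca-2,4,6,8,10-pentaenal | O=C/C(C)=C/C=C/C=C(C)/C=C/C=C(\C)[C@H]1C=C2C(C)(C)CCC[C@@]2(C)O1 | intermediate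
29 | {(2E,4E)-5-[(1S,2R)-1,2-dihydroxy-2,6,6-trimethylcyclohexyl]-3-methylpenta-2,4-dien-1-ylidene}triphenyl-λ5-phosphane | c1ccccc1P(c1ccccc1)(c1ccccc1)=C/C=C(C)/C=C/[C@]1(O)C(C)(C)CCC[C@@]1(C)O | intermediate
30 | (5R,6S,5'R,8'R)-5',8'-epoxy-5,6,5',8'-tetrahydro-β,β-carotene-5,6-diol (CNP0378030.1) | CC(/C=C/C=C(C)/C=C/[C@]1(O)C(C)(C)CCC[C@@]1(C)O)=C\C=C\C=C(C)\C=C\C=C(/C)[C@H]1C=C2C(C)(C)CCC[C@@]2(C)O1 | target

**Step count and risks**

Total step count: 15. Longest linear sequence: 9 steps (steps 1, 2, 3, 4, 6, 7, 8, 14, 15).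

The three steps most likely to fail:

Step 7. The vinylpalladium may be protonated before it inserts the alkene, or the neopentyl alkylpalladium may not be protonated fast enough for turnover. The fallback sets out from 12 and separates the two ring closures. N-Iodosuccinimide in CH2Cl2 at 0 °C gives, by iodocyclisation with the same axis-to-centre transfer, the vinyl iodide tert-butyl({(2E)-3-[(2R,5R)-4-iodo-5-methyl-5-(4-methylpent-4-en-1-yl)-2,5-dihydrofuran-2-yl]but-2-en-1-yl}oxy)dimethylsilane F1. A reductive Heck cyclisation (Pd(OAc)2, PPh3, HCO2Na, Et4NCl, DMF, 80 °C; zerovalent palladium inserts into the C–I bond, 6-exo insertion, hydride from formate) then closes the cyclohexane, and the route is rejoined at 13.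

Step 6. The crude allenal 7 may isomerise to the dienal, or the catalyst may not control C-4. The fallback sets out from 9 and gives up catalyst control in favour of separation. Hydrozirconation with Cp2Zr(H)Cl and iodinolysis give tert-butyl{[(2E)-3-iodobut-2-en-1-yl]oxy}dimethylsilane F2. Iodine–lithium exchange with t-BuLi at −78 °C gives {(2Z)-4-[(tert-butyldimethylsilyl)oxy]but-2-en-2-yl}lithium F3, which adds to 7 at −78 °C to give 12 together with its epimer (2E,4S,Ra)-1-[(tert-butyldimethylsilyl)oxy]-3,7,11-trimethyldodeca-2,5,6,11-tetraen-4-ol F4. The two diastereomers are separated by chromatography. F4 is recycled by Dess–Martin oxidation to (2E,Ra)-1-[(tert-butyldimethylsilyl)oxy]-3,7,11-trimethyldodeca-2,5,6,11-tetraen-4-one F5 and NaBH4/CeCl3 reduction, and the route is rejoined at 12.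

Step 10. The tetrasubstituted enol ether next to a quaternary carbon may be epoxidised slowly or with low selectivity. The fallback sets out from 16 and replaces the catalytic epoxidation by hydroxylation of an enolate with a stoichiometric chiral oxidant. KN(SiMe3)2 in THF at −78 °C gives potassium 2,6,6-trimethylcyclohex-1-en-1-olate F6, which is oxidised with (+)-[(8,8-dichlorocamphoryl)sulfonyl]oxaziridine (or its enantiomer, whichever gives the (R)-alcohol) and quenched with NH4Cl, and the route is rejoined at 18.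

Further compounds
F1 | step 7 | tert-butyl({(2E)-3-[(2R,5R)-4-iodo-5-methyl-5-(4-methylpent-4-en-1-yl)-2,5-dihydrofuran-2-yl]but-2-en-1-yl}oxy)dimethylsilane | CC(C)(C)[Si](C)(C)OC/C=C(\C)[C@H]1C=C(I)[C@@](C)(CCCC(C)=C)O1
F2 | step 6 | tert-butyl{[(2E)-3-iodobut-2-en-1-yl]oxy}dimethylsilane | CC(C)(C)[Si](C)(C)OC/C=C(\C)I
F3 | step 6 | {(2Z)-4-[(tert-butyldimethylsilyl)oxy]but-2-en-2-yl}lithium | CC(C)(C)[Si](C)(C)OC/C=C(\C)[Li]
F4 | step 6 | (2E,4S,Ra)-1-[(tert-butyldimethylsilyl)oxy]-3,7,11-trimethyldodeca-2,5,6,11-tetraen-4-ol | CC(C)(C)[Si](C)(C)OC/C=C(\C)[C@@H](O)C([H])=[C@]=C(C)CCCC(C)=C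
F5 | step 6 | (2E,Ra)-1-[(tert-butyldimethylsilyl)oxy]-3,7,11-trimethyldodeca-2,5,6,11-tetraen-4-one | CC(C)(C)[Si](C)(C)OC/C=C(\C)C(=O)C([H])=[C@]=C(C)CCCC(C)=C
F6 | step 10 | potassium 2,6,6-trimethylcyclohex-1-en-1-olate | [K+].[O-]C1=C(C)CCCC1(C)C
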